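## Structural features

Dysidenone B is a rearranged sesquiterpenoid (neoavarane) decalin joined through one methylene carbon (C11) to a 4‑hydroxy‑2‑methoxycyclopent‑2‑enone whose carbinol carbon also carries a methyl ester. The decalin is trans‑fused (C5 quaternary with a β‑methyl, C10 with an α‑hydrogen) and carries four contiguous stereocentres, C5, C10, C9 and C8. C8 is a second quaternary centre (α‑CH3, β‑CH2R), and the C9 methyl is axial and 1,3‑syn‑diaxial to the C5 methyl. Ring A holds a trisubstituted C3=C4 alkene with a C4 methyl next to quaternary C5. The five‑membered ring has two more stereocentres (the tertiary carbinol and the neighbouring CH that bears C11), insulated from the decalin by C11. Fragile groups are the β‑hydroxy ketone/α‑hydroxy ester (retro‑aldol, epimerisable CH), the vinylogous ester, and the C3=C4 alkene, whose protonation would start 1,2‑shifts toward C5. The real difficulty is the C5/C10/C9/C8 array with two quaternary carbons and a contra‑thermodynamic axial methyl, together with the lack of any stereochemical relay to the five‑membered ring. The key step uses the fact that C5 (quaternary, CH3) and C10 (H) are the β‑ and α‑carbons of a 3‑methylcyclohex‑2‑enone whose carbonyl is C9 in ring B, while C1–C4 of ring A with the C4 methyl map onto a 3‑oxygenated penta‑1,3‑diene.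

## Logic of the disconnections

**23 ⇒ 22.** The bond between the carbinol carbon and the C11‑bearing CH, and the ester C–OCH3 bond, are cut by reversing a 1,2‑acyl shift. The carbinol and ester carbons are the two carbons of a masked 1,2‑dione in 22. Both ring stereocentres and the ester vanish. The forward step must add methoxide to the dione tautomer and contract the ring; the remote decalin cannot bias the new carbinol centre, so separation of diastereomers is accepted.

**22 ⇒ 21 ⇒ 20.** Only C–O bonds change: the hydroxyl of 22 returns to a methyl ether (21) and the two quinone carbonyls return to aryl methyl ethers (20). A symmetric tetra‑oxygenated arene is inert to the enolate, dissolving‑metal and hydrogenation chemistry that builds the decalin. The forward steps need an oxidative demethylation that spares the C3=C4 alkene and a hydrolysis selective for the methoxy group next to the alkyl substituent.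

**20 ⇒ 19 ⇒ 17.** C3–H is exchanged for C3–O (19) and the enol triflate for the ketone (17), because a C3 oxygen is what the annulation leaves in ring A. Alkene placement becomes a question of enolate regiochemistry: the more substituted C3=C4 enolate must be trapped.

**17 ⇒ 16 ⇒ 15 ⇒ 14.** The C9–H bond is cut (16), the C3 carbonyl is re‑masked (15), and the exocyclic C9=CH2 bond is cut back to the C9 ketone (14). C9 is the carbonyl carbon of the original enone, and the ketone is the handle that controls C8. The forward steps need hydrogen delivered to the α face (an axial methyl made against thermodynamics), methylenation of a ketone flanked by a quaternary carbon, and a masked C3 carbonyl during that methylenation.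

**14 ⇒ 12 ⇒ 5 + 8.** The C8–CH3 bond and then the C8=C11 bond are cut. Both substituents of C8 are α to the C9 carbonyl, and bringing in C11 as an arylidene lets the enolate be generated only at C8. The whole arene is attached convergently and the quaternary centre falls back to a CH2. The ring fusion must already be trans so that axial methylation puts CH3 on the α face, and enolisation at C8 must not disturb C10.

**8 ⇒ 6.** The aryl–CHO bond is cut; forward, a directed lithiation and formylation.

**5 ⇒ 4.** No skeletal bond is cut; C10–H is inverted, because a cycloaddition can only deliver the cis fusion. The forward step needs an equilibrium on the trans side, so it is run while ring A still carries the C2=C3 silyl enol ether and the fixed 4α‑methyl.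

**4 ⇒ 2 + 3.** C4–C5 and C1–C10 are cut, opening ring A and removing three stereocentres. Both fragments are trivial, and the C9 carbonyl that activates the dienophile is the later handle for C8 and C9. The forward step needs face selection on a sluggish β‑methyl enone.

**2 ⇒ 1.** The O–Si bond is cut; forward, a (Z)‑selective soft enolisation.

## Other disconnections considered

**Alternative 1:** The C8–C11, C9–CH3, C5–CH3 and C10–H bonds of the aryl neoavarane A2 (the same compound as 20) are "un‑migrated" to the 11‑aryl drim‑7‑ene A1. In A1 the arylmethyl group sits on C9, the angular methyl on C10 and a gem‑dimethyl group on C4.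

- Forward step: BF3·OEt2 protonates C7=C8 of A1. The C8 cation is relayed by 1,2‑shifts of C11 (C9→C8), CH3 (C10→C9), H (C5→C10) and CH3 (C4→C5), and loss of H3 gives A2. No ring is formed.
- In its favour: A1 is a short step from chiral‑pool drimanes and aryllithium 7, so absolute configuration is bought, not made. One operation replaces steps 2–11 of the chosen plan. Each shift is suprafacial, so C8, C9, C10 and C5 follow from the substrate. The product is exactly 20, so steps 12–14 are shared.
- Against it here: the cascade must prefer migration of C11 over migration of the axial 9α‑hydrogen, which is better aligned with the empty orbital at C8 and leads to the isomeric skeleton with C9 quaternary. The methyl must then enter C9 on the face C11 has just left, so a discrete cation has to survive two further shifts while open to elimination or Friedel–Crafts capture by the electron‑rich arene. Termination (H3 against other protons) is under no external control.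
- Comparison: on structure the two plans converge on one compound. On mechanism the alternative stakes everything on the partition of one cationic cascade, whereas the chosen plan sets C5, C10, C8 and C9 in four separate, correctable operations. On step economy and on the source of absolute configuration the alternative is clearly the better plan. The chosen plan is more modular (either enantiomer, variation at C8 and C9).

**Alternative 2:** C9–C10 and C4–C5 are cut, opening rings B and A at once to the acyclic enyne A3. A3 has a terminal alkyne on a malonate carbon (C9/C8), an (E)‑trisubstituted C5=C10 alkene and a (Z)‑silyl enol ether at C3=C4.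

- Forward step: the chiral cationic monovalent gold catalyst from [DTBM‑MeO‑BIPHEP](AuCl)2 (ligand enantiomer giving A4) and AgSbF6 activates the alkyne. C10 attacks C9 (6‑exo‑dig) and the C5 cation is captured by C4 of the silyl enol ether. The product is the trans‑decalin A4 with a C9 exo‑methylene, a C3 ketone and a C8 gem‑diester.
- In its favour: two rings, two C–C bonds and the C5, C10 and C4 stereocentres come from one catalytic step. Anti addition across the (E)‑alkene gives the trans fusion directly, so the C10 question of step 3 does not arise; on this point the alternative is better than the chosen plan. The C9 methylene and C3 ketone arrive as they are in 16.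
- Against it here: C8 arrives as C(CO2Me)2. The two diastereotopic esters must be told apart and turned into CH3 and CH2Ar with the right configuration at a neopentyl centre. That costs several redox and C–C steps and raises a new stereo‑differentiation problem, which the chosen plan settles in steps 5 and 6 by substrate control. A3 needs a stereodefined trisubstituted alkene, an alkynyl malonate and a geometrically pure silyl enol ether that must survive a Lewis‑acidic gold/silver medium. Enantiocontrol for this terminator would have to be established, as it must for step 2 (equal on that count).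
- Comparison: on structure the alternative builds more per step and gets the ring fusion right. On mechanism a catalyst‑controlled cationic cyclisation and a catalyst‑controlled annulation carry comparable risk. On step economy the gain in the key step is likely to be spent on making A3 and resolving the gem‑diester, so no net saving is expected.

**Alternative 3:** C8–C9 and C7–C8 are cut, excising C8 from ring B. This leaves the cis‑fused hydrindanone A5 (ring A complete with its C3=C4 alkene, C9 ketone in a five‑membered ring) and the diazo ester A6 (methyl 2‑diazopropanoate), which supplies C8 with its methyl and the future C11 as an ester.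

- Forward step: Sc(OTf)3 with a chiral N,N′‑dioxide ligand promotes addition of A6 to the C9 carbonyl. C7 migrates from C9 to the diazo carbon with loss of N2, giving the ring‑expanded β‑keto ester A7 (cis‑fused, C8 quaternary with CH3 and CO2Me).
- In its favour: the C8 quaternary stereocentre is made in one catalyst‑controlled C–C bond formation, with the methylene C7 (not the methine C10) as the natural migrating group. Ring A is finished beforehand, so the enolate regiochemistry question of step 10 never arises; on that point it is better than the chosen plan.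
- Against it here: the ester is one carbon short of the arene, so C11 needs reduction, aryllithium addition and benzylic deoxygenation next to a ketone (three or four steps against the two of steps 5 and 6). The ligand must match or override the existing C5/C10 centres of A5. A7 is cis‑fused, so C10 must still be epimerised; this is the same thermodynamic question as step 3 (equal, arguably easier with C8 already quaternary). A5 needs its own enantioselective synthesis. C9 methylenation and hydrogenation remain as in steps 7 and 9.
- Comparison: on structure both plans reach a C9 ketone with the C8 substituents in place. On mechanism the alternative relies on catalyst control at C8, where the chosen plan relies on well‑understood axial alkylation. On step economy the two are expected to be similar, with the alternative longer before its key step and the chosen plan longer in ring A.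

Key step: step 2

Remarks on conventions and assumptions:
- Numbering is that of the terpenoid: ring A = C1, C2, C3, C4, C5, C10; ring B = C5–C10; C11 is the CH2 on C8. β is the face of the C5 methyl and α the opposite face.
- Assumption: the (S)‑configured oxazaborolidinium ion is taken to expose the Si face at C3 of 3, by analogy with unsubstituted 2‑cycloalkenones. If the sense proves opposite, the (R)‑catalyst is used with no other change.
- Assumption: C4 may epimerise after step 8. This is of no consequence because C4 becomes sp2 in step 10; the SMILES show the 4α‑methyl.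

## Route

Step 1
Reactants: 1 pent‑1‑en‑3‑one
Product: 2 (Z)‑3‑(tert‑butyldimethylsilyloxy)penta‑1,3‑diene
Conditions: TBSOTf, Et3N, Et2O, 0 °C → rt
Reagents that add atoms: tert‑butyldimethylsilyl trifluoromethanesulfonate, CC(C)(C)[Si](C)(C)OS(=O)(=O)C(F)(F)F
Why: Soft enolisation (O‑silylation, then amine deprotonation of the ethyl group) gives the silyl dienol ether; ethyl ketones give the (Z)‑enol ether under these conditions, which puts the methyl on the outside of the s‑cis diene.

Step 2
Reactants: 2 (Z)‑3‑(tert‑butyldimethylsilyloxy)penta‑1,3‑diene, 3 3‑methylcyclohex‑2‑enone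
Product: 4 cis‑fused 3‑(tert‑butyldimethylsilyloxy)‑4α,5β‑dimethyl‑10β‑H‑decal‑2‑en‑9‑one
Conditions: (S)‑3,3‑diphenyl‑1‑(o‑tolyl)tetrahydropyrrolo[1,2‑c][1,3,2]oxazaborole (20 mol%), Tf2NH (16 mol%), 2 (2 equiv), CH2Cl2, −40 → −20 °C
Reagents that add atoms: none
Why: Proposed new method: the N‑protonated oxazaborolidine binds the carbonyl oxygen of 3 and lowers its LUMO, so that the nucleophilic, methyl‑bearing terminus (C4) of 2 bonds to the β‑carbon (future C5) and C1 to the α‑carbon (future C10), either in one asynchronous [4+2] step or as Mukaiyama–Michael addition followed by Michael closure of the vinyl oxocarbenium ion onto the boron enolate; the closest known reaction type is the oxazaborolidinium‑catalysed enantioselective Diels–Alder reaction of 2‑silyloxydienes with 2‑cycloalkenones, together with the racemic strong‑acid‑promoted annulation of β‑alkyl cycloalkenones with hindered 2‑silyloxydienes, but enantiocontrol with a β,β‑disubstituted enone that creates a quaternary centre has not been shown. Ring A closes as a six‑membered ring by [4+2] cycloaddition (6‑endo Michael closure in the stepwise limit), leaving the C2=C3 silyl enol ether. C5 is controlled by the catalyst, whose aryl group should shield one enone face so that the diene adds to the Si face at C3 of 3. C10 follows from suprafacial addition to the ring alkene, hence the cis fusion that step 3 corrects. C4 is controlled by the endo approach of the (Z)‑diene with its outside methyl, which places the C4 methyl trans to the C5 methyl. Regioselectivity is secured by the silyloxy group, which makes the methyl‑bearing diene terminus the nucleophilic one. The selectivity needed is face discrimination against an achiral background pathway, which is why the acid is kept below the amount of oxazaborolidine and the temperature low.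

Step 3
Reactants: 4 cis‑fused 3‑(tert‑butyldimethylsilyloxy)‑4α,5β‑dimethyl‑10β‑H‑decal‑2‑en‑9‑one
Product: 5 trans‑fused 3‑(tert‑butyldimethylsilyloxy)‑4α,5β‑dimethyl‑10α‑H‑decal‑2‑en‑9‑one
Conditions: DBU (1 equiv), PhMe, 80 °C, to equilibrium; residual 4 recycled
Reagents that add atoms: none
Why: Base‑mediated thermodynamic epimerisation by reversible enolisation toward C10, the only invertible centre α to the ketone (the silyl enol ether freezes C4). With the 4α‑methyl fixed, the trans isomer keeps it pseudoaxial, whereas one cis conformer must place it pseudoequatorial beside the C3 silyloxy group (A(1,2) strain) and the other pushes it over ring B, so trans should dominate even though simple angular‑methyl 1‑decalones are nearly balanced. C10 ends with α‑H, anti to the C5 methyl.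

Step 4
Reactants: 6 1,2,4,5‑tetramethoxybenzene
Product: 8 2,3,5,6‑tetramethoxybenzaldehyde, via 2,3,5,6‑tetramethoxyphenyllithium 7 (not isolated)
Conditions: n‑BuLi, TMEDA, THF, 0 °C; DMF, 0 °C → rt; aq. HCl
Reagents that add atoms: N,N‑dimethylformamide, CN(C)C=O
Why: Directed ortho‑lithiation at a position flanked by two methoxy groups (the two free positions are equivalent), then formylation of the aryllithium with DMF.

Step 5
Reactants: 5 trans‑fused 3‑(tert‑butyldimethylsilyloxy)‑4α,5β‑dimethyl‑10α‑H‑decal‑2‑en‑9‑one, 8 2,3,5,6‑tetramethoxybenzaldehyde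
Product: 12 (E)‑8‑(2,3,5,6‑tetramethoxybenzylidene)‑3‑(tert‑butyldimethylsilyloxy)‑4α,5β‑dimethyl‑10α‑H‑decal‑2‑en‑9‑one, via C8 lithium enolate 9 (not isolated), via lithium aldolate 10 (not isolated), via benzylic mesylate 11 (not isolated)
Conditions: LiN(iPr)2, THF, −78 °C; 8, −78 °C; MsCl, −78 → 0 °C; DBU, rt
Reagents that add atoms: none
Why: Kinetic deprotonation by the hindered amide occurs at the C8 methylene, not at the C10 methine next to quaternary C5, so the ring fusion is untouched. Aldol addition, O‑mesylation and E1cB elimination give the (E)‑arylidene ketone: a Claisen–Schmidt condensation run stepwise so that no hydroxide or alcohol touches the silyl enol ether, which masks the C3 carbonyl and blocks condensation at C2.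

Step 6
Reactants: 12 (E)‑8‑(2,3,5,6‑tetramethoxybenzylidene)‑3‑(tert‑butyldimethylsilyloxy)‑4α,5β‑dimethyl‑10α‑H‑decal‑2‑en‑9‑one
Product: 14 3‑(tert‑butyldimethylsilyloxy)‑4α,5β,8α‑trimethyl‑8β‑(2,3,5,6‑tetramethoxybenzyl)‑10α‑H‑decal‑2‑en‑9‑one, via 8‑arylmethyl lithium enolate 13 (not isolated)
Conditions: Li (2.2 equiv), NH3(l)/THF, t‑BuOH (1.0 equiv), −78 °C; isoprene; MeI, −78 → −33 °C
Reagents that add atoms: iodomethane, CI
Why: Birch‑type reductive alkylation: two‑electron reduction of the aryl‑conjugated enone gives the C8=C9 lithium enolate regiospecifically, with C10 never enolised. Methyl iodide attacks the trans‑fused enolate axially on the α face through a chair‑like transition state (only axial hydrogens at C6 and C10 on that face), so C8 receives α‑CH3 and keeps the arylmethyl group β.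

Step 7
Reactants: 14 3‑(tert‑butyldimethylsilyloxy)‑4α,5β,8α‑trimethyl‑8β‑(2,3,5,6‑tetramethoxybenzyl)‑10α‑H‑decal‑2‑en‑9‑one
Product: 15 3‑(tert‑butyldimethylsilyloxy)‑4α,5β,8α‑trimethyl‑9‑methylene‑8β‑(2,3,5,6‑tetramethoxybenzyl)‑10α‑H‑decal‑2‑ene
Conditions: Cp2TiMe2 (3 equiv), PhMe, 80 °C, dark
Reagents that add atoms: dimethyltitanocene, C[Ti](C)(C1C=CC=C1)C1C=CC=C1
Why: Carbonyl methylenation through a titanium methylidene and an oxatitanacyclobutane; the reagent is non‑basic, so C10 is not epimerised, and it tolerates the silyl enol ether. That enol ether keeps the less hindered C3 carbonyl masked, which would otherwise react first.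

Step 8
Reactants: 15 3‑(tert‑butyldimethylsilyloxy)‑4α,5β,8α‑trimethyl‑9‑methylene‑8β‑(2,3,5,6‑tetramethoxybenzyl)‑10α‑H‑decal‑2‑ene
Product: 16 4α,5β,8α‑trimethyl‑9‑methylene‑8β‑(2,3,5,6‑tetramethoxybenzyl)‑10α‑H‑decalin‑3‑one
Conditions: Bu4NF, AcOH, THF, 0 °C
Reagents that add atoms: none
Why: Fluoride cleaves the Si–O bond and acetic acid protonates the enolate at C2 to release the C3 ketone. The buffered, non‑acidic medium protects the 1,1‑disubstituted alkene from protonation and cationic rearrangement at C9/C8.

Step 9
Reactants: 16 4α,5β,8α‑trimethyl‑9‑methylene‑8β‑(2,3,5,6‑tetramethoxybenzyl)‑10α‑H‑decalin‑3‑one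
Product: 17 4α,5β,8α,9β‑tetramethyl‑8β‑(2,3,5,6‑tetramethoxybenzyl)‑9α‑H‑10α‑H‑decalin‑3‑one
Conditions: H2 (3 atm), PtO2, EtOAc, rt
Reagents that add atoms: none
Why: Heterogeneous syn‑hydrogenation of the only C=C present (ketone and arene are inert here). The β lobe of the exocyclic π bond points over ring B at the syn‑axial C5 methyl and the C7 axial hydrogen, while the α lobe points outward past the adjacent axial 8α‑methyl, so hydrogen should arrive on the α face and give 9α‑H with the axial 9β‑methyl. PtO2 is chosen over palladium to limit migration of the double bond into the ring fusion.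

Step 10
Reactants: 17 4α,5β,8α,9β‑tetramethyl‑8β‑(2,3,5,6‑tetramethoxybenzyl)‑9α‑H‑10α‑H‑decalin‑3‑one
Product: 19 4,5β,8α,9β‑tetramethyl‑8β‑(2,3,5,6‑tetramethoxybenzyl)‑10α‑H‑decal‑3‑en‑3‑yl trifluoromethanesulfonate, via C3=C4 lithium enolate 18 (not isolated)
Conditions: LiN(iPr)2 (0.95 equiv), THF, −78 °C → rt, 2 h; PhNTf2, 0 °C → rt
Reagents that add atoms: N‑phenylbis(trifluoromethanesulfonimide), O=S(=O)(N(c1ccccc1)S(=O)(=O)C(F)(F)F)C(F)(F)F
Why: With a slight deficit of base the lithium enolates equilibrate by proton transfer through residual ketone, which should funnel both C4 epimers into the more substituted C3=C4 enolate. O‑Triflation with the N‑aryl triflimide then fixes that regiochemistry as the enol triflate.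

Step 11
Reactants: 19 4,5β,8α,9β‑tetramethyl‑8β‑(2,3,5,6‑tetramethoxybenzyl)‑10α‑H‑decal‑3‑en‑3‑yl trifluoromethanesulfonate
Product: 20 1,2,4,5‑tetramethoxy‑3‑[(4,5β,8α,9β‑tetramethyl‑10α‑H‑decal‑3‑en‑8β‑yl)methyl]benzene
Conditions: Pd(OAc)2 (5 mol%), PPh3, n‑Bu3N, HCO2H, DMF, 60 °C
Reagents that add atoms: none
Why: Palladium‑catalysed formate reduction of an enol triflate: oxidative addition of zerovalent palladium into C–OTf, formate exchange with loss of CO2, and C–H reductive elimination. The double bond stays at C3=C4.

Step 12
Reactants: 20 1,2,4,5‑tetramethoxy‑3‑[(4,5β,8α,9β‑tetramethyl‑10α‑H‑decal‑3‑en‑8β‑yl)methyl]benzene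
Product: 21 2,5‑dimethoxy‑3‑[(4,5β,8α,9β‑tetramethyl‑10α‑H‑decal‑3‑en‑8β‑yl)methyl]‑1,4‑benzoquinone
Conditions: (NH4)2Ce(NO3)6 (2.5 equiv), MeCN/H2O, 0 °C, 15 min
Reagents that add atoms: water, O
Why: Oxidative demethylation of a para‑dimethoxy pair by tetravalent cerium through the arene radical cation and attack of water at the ipso carbons, with loss of two methanol. The two para pairs of the arene are symmetry‑equivalent, so one quinone forms, and the short cold exposure should spare the hindered trisubstituted alkene.

Step 13
Reactants: 21 2,5‑dimethoxy‑3‑[(4,5β,8α,9β‑tetramethyl‑10α‑H‑decal‑3‑en‑8β‑yl)methyl]‑1,4‑benzoquinone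
Product: 22 2‑hydroxy‑5‑methoxy‑3‑[(4,5β,8α,9β‑tetramethyl‑10α‑H‑decal‑3‑en‑8β‑yl)methyl]‑1,4‑benzoquinone
Conditions: KOH, MeOH/H2O, rt; then 1 M HCl
Reagents that add atoms: potassium hydroxide, [K+].[OH-]
Why: Addition–elimination of hydroxide at a vinylogous ester. The methoxy group flanked by the alkyl substituent is twisted out of conjugation and is the more electrophilic one, and the vinylogous carboxylate formed resists a second substitution.

Step 14
Reactants: 22 2‑hydroxy‑5‑methoxy‑3‑[(4,5β,8α,9β‑tetramethyl‑10α‑H‑decal‑3‑en‑8β‑yl)methyl]‑1,4‑benzoquinone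
Product: 23 dysidenone B (methyl 1‑hydroxy‑3‑methoxy‑4‑oxo‑5‑[(4,5β,8α,9β‑tetramethyl‑10α‑H‑decal‑3‑en‑8β‑yl)methyl]cyclopent‑2‑ene‑1‑carboxylate with 1‑OH trans to the C5 substituent and absolute configuration as in the SMILES)
Conditions: NaOMe (3 equiv), MeOH, 60 °C; AcOH; preparative HPLC
Reagents that add atoms: methanol (as sodium methoxide), CO
Why: Benzilic ester rearrangement of the hydroxyquinone in its 1,2‑dione (cyclohexene‑1,2,4‑trione) form: methanol/methoxide adds to the carbonyl next to the alkyl‑bearing carbon, and that carbon migrates to the neighbouring carbonyl, which becomes the tertiary alkoxide while the migration origin becomes the methyl ester. The CH centre α to the ketone equilibrates under the base, but the carbinol configuration forms without influence from the remote decalin, so 23 is expected together with its ring diastereomers and is isolated by HPLC (its CH epimer can be re‑equilibrated).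

## Compound list

1 | pent‑1‑en‑3‑one | CCC(=O)C=C | starting material
2 | (Z)‑3‑(tert‑butyldimethylsilyloxy)penta‑1,3‑diene | C=C/C(O[Si](C)(C)C(C)(C)C)=C/C | intermediate
3 | 3‑methylcyclohex‑2‑enone | CC1=CC(=O)CCC1 | starting material
4 | cis‑fused 3‑(tert‑butyldimethylsilyloxy)‑4α,5β‑dimethyl‑10β‑H‑decal‑2‑en‑9‑one | O=C1CCC[C@]2(C)[C@H](C)C(O[Si](C)(C)C(C)(C)C)=CC[C@H]12 | intermediate
5 | trans‑fused 3‑(tert‑butyldimethylsilyloxy)‑4α,5β‑dimethyl‑10α‑H‑decal‑2‑en‑9‑one | O=C1CCC[C@]2(C)[C@H](C)C(O[Si](C)(C)C(C)(C)C)=CC[C@@H]12 | intermediate
6 | 1,2,4,5‑tetramethoxybenzene | COc1cc(OC)c(OC)cc1OC | starting material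
7 | 2,3,5,6‑tetramethoxyphenyllithium | [Li]c1c(OC)c(OC)cc(OC)c1OC | intermediate (not isolated)
8 | 2,3,5,6‑tetramethoxybenzaldehyde | O=Cc1c(OC)c(OC)cc(OC)c1OC | intermediate
9 | C8=C9 lithium enolate of 5 | [Li]OC1=CCC[C@]2(C)[C@H](C)C(O[Si](C)(C)C(C)(C)C)=CC[C@@H]12 | intermediate (not isolated)
10 | lithium aldolate from 9 and 8 (mixture at C8 and C11) | O=C1C(C(O[Li])c3c(OC)c(OC)cc(OC)c3OC)CC[C@]2(C)[C@H](C)C(O[Si](C)(C)C(C)(C)C)=CC[C@@H]12 | intermediate (not isolated)
11 | C11 methanesulfonate of the aldol adduct (mixture at C8 and C11) | O=C1C(C(OS(C)(=O)=O)c3c(OC)c(OC)cc(OC)c3OC)CC[C@]2(C)[C@H](C)C(O[Si](C)(C)C(C)(C)C)=CC[C@@H]12 | intermediate (not isolated)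
12 | (E)‑8‑(2,3,5,6‑tetramethoxybenzylidene)‑3‑(tert‑butyldimethylsilyloxy)‑4α,5β‑dimethyl‑10α‑H‑decal‑2‑en‑9‑one | O=C1/C(=C/c3c(OC)c(OC)cc(OC)c3OC)CC[C@]2(C)[C@H](C)C(O[Si](C)(C)C(C)(C)C)=CC[C@@H]12 | intermediate
13 | C8=C9 lithium enolate carrying the 8‑(2,3,5,6‑tetramethoxybenzyl) group | [Li]OC1=C(Cc3c(OC)c(OC)cc(OC)c3OC)CC[C@]2(C)[C@H](C)C(O[Si](C)(C)C(C)(C)C)=CC[C@@H]12 | intermediate (not isolated)
14 | 3‑(tert‑butyldimethylsilyloxy)‑4α,5β,8α‑trimethyl‑8β‑(2,3,5,6‑tetramethoxybenzyl)‑10α‑H‑decal‑2‑en‑9‑one | O=C1[C@@](C)(Cc3c(OC)c(OC)cc(OC)c3OC)CC[C@]2(C)[C@H](C)C(O[Si](C)(C)C(C)(C)C)=CC[C@@H]12 | intermediate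
15 | 3‑(tert‑butyldimethylsilyloxy)‑4α,5β,8α‑trimethyl‑9‑methylene‑8β‑(2,3,5,6‑tetramethoxybenzyl)‑10α‑H‑decal‑2‑ene | C=C1[C@@](C)(Cc3c(OC)c(OC)cc(OC)c3OC)CC[C@]2(C)[C@H](C)C(O[Si](C)(C)C(C)(C)C)=CC[C@@H]12 | intermediate
16 | 4α,5β,8α‑trimethyl‑9‑methylene‑8β‑(2,3,5,6‑tetramethoxybenzyl)‑10α‑H‑decalin‑3‑one | C=C1[C@@](C)(Cc3c(OC)c(OC)cc(OC)c3OC)CC[C@]2(C)[C@H](C)C(=O)CC[C@@H]12 | intermediate
17 | 4α,5β,8α,9β‑tetramethyl‑8β‑(2,3,5,6‑tetramethoxybenzyl)‑9α‑H‑10α‑H‑decalin‑3‑one | C[C@H]1[C@@](C)(Cc3c(OC)c(OC)cc(OC)c3OC)CC[C@]2(C)[C@H](C)C(=O)CC[C@@H]12 | intermediate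
18 | C3=C4 lithium enolate of 17 | C[C@H]1[C@@](C)(Cc3c(OC)c(OC)cc(OC)c3OC)CC[C@]2(C)C(C)=C(O[Li])CC[C@@H]12 | intermediate (not isolated)
19 | 4,5β,8α,9β‑tetramethyl‑8β‑(2,3,5,6‑tetramethoxybenzyl)‑10α‑H‑decal‑3‑en‑3‑yl trifluoromethanesulfonate | C[C@H]1[C@@](C)(Cc3c(OC)c(OC)cc(OC)c3OC)CC[C@]2(C)C(C)=C(OS(=O)(=O)C(F)(F)F)CC[C@@H]12 | intermediate
20 | 1,2,4,5‑tetramethoxy‑3‑[(4,5β,8α,9β‑tetramethyl‑10α‑H‑decal‑3‑en‑8β‑yl)methyl]benzene | COc1cc(OC)c(OC)c(C[C@@]2(C)CC[C@]3(C)C(C)=CCC[C@H]3[C@H]2C)c1OC | intermediate
21 | 2,5‑dimethoxy‑3‑[(4,5β,8α,9β‑tetramethyl‑10α‑H‑decal‑3‑en‑8β‑yl)methyl]‑1,4‑benzoquinone | O=C1C(C[C@@]2(C)CC[C@]3(C)C(C)=CCC[C@H]3[C@H]2C)=C(OC)C(=O)C=C1OC | intermediate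
22 | 2‑hydroxy‑5‑methoxy‑3‑[(4,5β,8α,9β‑tetramethyl‑10α‑H‑decal‑3‑en‑8β‑yl)methyl]‑1,4‑benzoquinone | O=C1C(C[C@@]2(C)CC[C@]3(C)C(C)=CCC[C@H]3[C@H]2C)=C(O)C(=O)C=C1OC | intermediate
23 | dysidenone B | COC(=O)[C@@]1(O)C=C(OC)C(=O)[C@H]1C[C@@]1(C)CC[C@]2(C)C(C)=CCC[C@H]2[C@H]1C | target

## Step count and least certain steps

Total step count: 14. Longest linear sequence: 13 (steps 1–3 and 5–14; step 4 is the convergent branch).

**Step 2 (key step, proposed new method).**
- What may go wrong: loss of face selection through a racemic background pathway. Protodesilylation of 2 by the acid generates an achiral silyl triflimide that can catalyse the Mukaiyama–Michael/Michael sequence, and the β‑methyl enone reacts slowly enough for this to compete. Slow conversion and erosion of the C4/C5 relative configuration in a stepwise pathway are further risks.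
- Fallback (known chemistry): setting out from 2 and 3, the same union is run with an achiral promoter of established scope for hindered 2‑silyloxydienes and β‑alkyl cycloalkenones (Tf2NH 5 mol%, CH2Cl2, −40 °C, or AlBr3/AlMe3). This should give 4 as a racemate, that is together with its mirror image ent‑4 F1. DBU equilibration as in step 3 gives the racemic trans ketone, 5 together with ent‑5 F2. The enantiomers are separated by preparative chromatography on a chiral stationary phase, and the route is rejoined at 5.

**Step 3.**
- What may go wrong: incomplete inversion at C10, because the equilibrium may lie less far on the trans side than the conformational argument predicts (the parent angular‑methyl 1‑decalones are nearly balanced). Slow enolisation of the hindered methine is a second risk.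
- Fallback: setting out from 4, the order of the C8 alkylations is inverted and the epimerisation is postponed.
  - Kinetic enolisation (LiN(iPr)2, THF, −78 °C) and MeI give the cis‑fused 8‑methyl ketone F3 (C8 epimers).
  - In parallel, 8 is reduced (NaBH4, MeOH) to (2,3,5,6‑tetramethoxyphenyl)methanol F4 and converted (PBr3, Et2O, 0 °C) into 2,3,5,6‑tetramethoxybenzyl bromide F5.
  - Deprotonation of F3 at C8 (KN(SiMe3)2, THF, −78 °C; the C10 hydrogen is screened by quaternary C5) and alkylation with F5 should occur on the β face of the cis‑decalin enolate, anti to the pseudoaxial C10–C1 bond. This gives the cis‑fused 8α‑methyl‑8β‑arylmethyl ketone F6.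
  - In F6 one cis conformer has the 8α‑methyl syn‑diaxial to C1 and the other forces the 4α‑methyl against ring B. Base equilibration (DBU, PhMe, 80 °C) at this stage should therefore favour the trans isomer decisively; this is 14, where the route is rejoined.

**Step 7.**
- What may go wrong: failure of the carbonyl to engage the titanium methylidene for steric reasons (C9 lies between quaternary C8 and a methine next to quaternary C5), with slow decomposition of the reagent instead.
- Fallback: setting out from 14, a Peterson olefination in two stages. Me3SiCH2Li with CeCl3 (THF, −78 → 0 °C), the smallest one‑carbon nucleophile available, adds to C9 to give the β‑hydroxysilane F7. KH (THF, 50 °C) then induces syn‑elimination of silanolate to give 15, where the route is rejoined.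

**Step 10.**
- What may go wrong: trapping of the less substituted C2=C3 enolate, if enolate equilibration is incomplete or if strain between the C4 methyl and C6 erodes the preference for the tetrasubstituted enolate.
- Fallback: setting out from 17, regiospecific kinetic triflation (LiN(iPr)2, THF, −78 °C; PhNTf2) gives the C2=C3 enol triflate F8. This is reduced under the conditions of step 11 to the C2=C3 alkene F9. RhCl3·3H2O in EtOH at 80 °C then moves the double bond by metal hydride addition–elimination into the more substituted C3=C4 position, giving 20, where the route is rejoined.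

**Step 14.**
- What may go wrong: no contraction, because the base merely parks the substrate as its unreactive vinylogous carboxylate; retro‑aldol opening of the β‑hydroxy ketone product on prolonged heating; and unselective formation of the carbinol configuration, since the decalin is too remote to direct it, so that 23 is only one of up to four ring diastereomers.
- Fallback: setting out from 22, a classical benzilic acid rearrangement with Ba(OH)2 in aqueous dioxane (the divalent cation chelates the dione tautomer) gives the ring‑contracted hydroxy acid F10 as a diastereomer mixture. Me3SiCHN2 in MeOH/PhMe esterifies it to 23, which is isolated by HPLC as before; the CH epimer is recycled by base equilibration.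

## Further compounds

F1 | step 2 | ent‑4, mirror image of 4 | O=C1CCC[C@@]2(C)[C@@H](C)C(O[Si](C)(C)C(C)(C)C)=CC[C@@H]12
F2 | step 2 | ent‑5, mirror image of 5 | O=C1CCC[C@@]2(C)[C@@H](C)C(O[Si](C)(C)C(C)(C)C)=CC[C@H]12
F3 | step 3 | cis‑fused 3‑(tert‑butyldimethylsilyloxy)‑4α,5β,8‑trimethyl‑10β‑H‑decal‑2‑en‑9‑one (C8 epimers) | O=C1C(C)CC[C@]2(C)[C@H](C)C(O[Si](C)(C)C(C)(C)C)=CC[C@H]12
F4 | step 3 | (2,3,5,6‑tetramethoxyphenyl)methanol | OCc1c(OC)c(OC)cc(OC)c1OC
F5 | step 3 | 2,3,5,6‑tetramethoxybenzyl bromide | BrCc1c(OC)c(OC)cc(OC)c1OC
F6 | step 3 | cis‑fused 3‑(tert‑butyldimethylsilyloxy)‑4α,5β,8α‑trimethyl‑8β‑(2,3,5,6‑tetramethoxybenzyl)‑10β‑H‑decal‑2‑en‑9‑one | O=C1[C@@](C)(Cc3c(OC)c(OC)cc(OC)c3OC)CC[C@]2(C)[C@H](C)C(O[Si](C)(C)C(C)(C)C)=CC[C@H]12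
F7 | step 7 | 9‑hydroxy‑9‑(trimethylsilylmethyl) adduct of 14 (C9 configuration open) | C[Si](C)(C)CC1(O)[C@@](C)(Cc3c(OC)c(OC)cc(OC)c3OC)CC[C@]2(C)[C@H](C)C(O[Si](C)(C)C(C)(C)C)=CC[C@@H]12
F8 | step 10 | 4α,5β,8α,9β‑tetramethyl‑8β‑(2,3,5,6‑tetramethoxybenzyl)‑10α‑H‑decal‑2‑en‑3‑yl trifluoromethanesulfonate | C[C@H]1[C@@](C)(Cc3c(OC)c(OC)cc(OC)c3OC)CC[C@]2(C)[C@H](C)C(OS(=O)(=O)C(F)(F)F)=CC[C@@H]12
F9 | step 10 | 1,2,4,5‑tetramethoxy‑3‑[(4α,5β,8α,9β‑tetramethyl‑10α‑H‑decal‑2‑en‑8β‑yl)methyl]benzene | C[C@H]1[C@@](C)(Cc3c(OC)c(OC)cc(OC)c3OC)CC[C@]2(C)[C@H](C)C=CC[C@@H]12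
F10 | step 14 | 1‑hydroxy‑3‑methoxy‑4‑oxo‑5‑[(4,5β,8α,9β‑tetramethyl‑10α‑H‑decal‑3‑en‑8β‑yl)methyl]cyclopent‑2‑ene‑1‑carboxylic acid | OC(=O)[C@@]1(O)C=C(OC)C(=O)[C@H]1C[C@@]1(C)CC[C@]2(C)C(C)=CCC[C@H]2[C@H]1C
A1 | alternative 1 | 11‑(2,3,5,6‑tetramethoxyphenyl)drim‑7‑ene | COc1cc(OC)c(OC)c(C[C@H]2C(C)=CC[C@H]3C(C)(C)CCC[C@]23C)c1OC
A2 | alternative 1 | aryl neoavarane, identical with 20 | COc1cc(OC)c(OC)c(C[C@@]2(C)CC[C@]3(C)C(C)=CCC[C@H]3[C@H]2C)c1OC
A3 | alternative 2 | dimethyl 2‑ethynyl‑2‑[(3E,7Z)‑7‑(tert‑butyldimethylsilyloxy)‑3‑methylnona‑3,7‑dien‑1‑yl]propanedioate | C#CC(C(=O)OC)(C(=O)OC)CC/C(C)=C/CC/C(O[Si](C)(C)C(C)(C)C)=C/C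
A4 | alternative 2 | dimethyl trans‑fused 4β,5β‑dimethyl‑9‑methylene‑3‑oxo‑10α‑H‑decalin‑8,8‑dicarboxylate | C=C1C(C(=O)OC)(C(=O)OC)CC[C@]2(C)[C@@H](C)C(=O)CC[C@H]21
A5 | alternative 3 | cis‑fused 3a,4‑dimethyl‑2,3,3a,6,7,7a‑hexahydroinden‑1‑one | O=C1CC[C@]2(C)C(C)=CCC[C@H]12
A6 | alternative 3 | methyl 2‑diazopropanoate | COC(=O)C(C)=[N+]=[N-]
A7 | alternative 3 | methyl cis‑fused 4,5β,8α‑trimethyl‑9‑oxo‑10β‑H‑decal‑3‑ene‑8β‑carboxylate | COC(=O)[C@@]1(C)CC[C@]2(C)C(C)=CCC[C@@H]2C1=O
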